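Slowness was what I looked for first in this closed flask, where solid Sub meets Ptn to give Tgt, but in the spring run Sub already read 0.2% at 1.33 min.

| setting | spring | winter | flask |
|---|---|---|---|
| Sub | 0.10 M | 0.10 M | 0.10 M |
| Ptn | 0.13 M | 0.13 M | 0.130 M |
| temperature | 110 °C | 95 °C | 110 °C |
| remark | the very flask that is asked about, followed so far | run made earlier |  |
| time |  |  | 20 min |

| run | time / min | Tgt / % | Sub / % |
|---|---|---|---|
| spring | 1.00 | 42.0 | 23.3 |
| spring | 1.33 | 48.3 | 0.2 |
| spring | 2.00 | 39.4 | 0.8 |
| spring | 3.00 | 41.8 | 0 |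
| spring | 5.00 | 40.2 | 0 |
| spring | 8.00 | 38.8 | 0 |
| spring | 12.0 | 38.6 | 0.1 |
| winter | 2.00 | 49.9 | 1.1 |
| winter | 3.00 | 36.6 | 1.1 |
| winter | 4.00 | 32.8 | 1.2 |
| winter | 6.00 | 32.0 | 1.5 |
| winter | 10.0 | 31.6 | 0 |
| winter | 15.0 | 31.3 | 0 |
| winter | 25.0 | 30.5 | 0.9 |

(standard deviation of a reading: 1 percentage point)

- additions bring no volume worth counting
- at the start none of Sub is in solution
- a reading or a percentage of Tgt counts all its forms, free or not

- Sunday's: change nothing and wait 20 min more
- Thursday's: at 20 min add Ptn, 50.0% of the amount charged, then wait 20 min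
- Monday's: at 20 min raise the temperature by 15 K, then wait 20 min

- Tgt, in percent of the Sub first charged, at 20 min
- the remedy with the largest gain of Tgt, or "none" below 2 percentage points (Sunday's / Thursday's / Monday's / none)
- Tgt present, in percent of the Sub first charged, after Sunday's
- Tgt present, in percent of the Sub first charged, after Thursday's

In the spring run Tgt had climbed to 42.0% by 1.00 min, already above Sub at 23.3%. The knee came at 1.33 min, where Sub read 0.2% and Tgt peaked at a reading of 48.3%. By 5.00 min the curve had dropped to a flat level, which I read as 39.2%. The highest reading of the winter run was 49.9%, and that run flattened by 6.00 min at 31.3%, lower than the spring level.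

I took a fall that stopped at a different height for each temperature as a balance between Tgt and a partner made from it, thermodynamic rather than kinetic control. So I carried 1.55 at 110 °C and 2.19 at 95 °C: the level ratio, the parts of reacted Sub not standing as Tgt per part standing as Tgt.

The spring level arrived sooner than the 20 min asked about, so I reckoned 39.2% for this flask now and after Sunday's. Monday's rise of 15 K repeats the step between the two runs, so I multiplied the ratio once more by the same factor, to 1.10. That gave 47.7%, a gain of 8.5 percentage points, larger than 2 points. No run showed added Ptn, so I held Thursday's at the level, and my choice was Monday's.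

The forecast gave 37% now, 34.5% after Sunday's, 1% after Thursday's and none as the best remedy, holding that “the plateau means Ptn is exhausted”.

The flask gave 39.7% now and 39.7% after Sunday's, a gain of 0 points; Thursday's gave 44.8%, a gain of 5.1 points; Monday's gained 8.5 points, so the best was Monday's.

    Sub ⇌ Sub2, rate k1*(cs1 - [Sub2]) while solid is left; crystals form when [Sub2] > cs1 (solubility = 0.0680 M, k = 0.0190 /s)
    Sub2 + Ptn → Tgt (k = 8.00 /M/s, Ea = 69.0 kJ/mol)
    Ptn + Tgt ⇌ Imd, settled at all times (K = 4.60 /M, ΔH = −19.0 kJ/mol)
    Tgt ⇌ Ofp (K = 1.70, k = 0.0500 /s, Ea = 90.0 kJ/mol, ΔH = −31.0 kJ/mol)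
    Spx ⇌ Tgt, rate k5*(cs5 - [Tgt]) while solid is left; crystals form when [Tgt] > cs5 (solubility = 0.0830 M, k = 0.700 /s)
    (constants at 110 °C)

At 20 min this flask held Ofp against Tgt at 1.52, with 19.8% of its Ptn free. The neighbour with 0.078 M of Ptn had Ptn as limiting reagent, 0% left, so the reacted share was 78.0%, and my ratio put its Tgt at 30.6%. At 20 min it gave 28.9%, with Ofp at 49.1%. Its Imd, counted within Tgt, stood at 0% against 4.21% in this flask.

(The earlier runs and the new flask stem from a simulated flask on assumed constants; the scatter is artificial.)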